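**Assumption:** the target has no stereocenters (gem-dimethyl groups, no E/Z element), so "single enantiomer" is moot. Selectivity in the Claisen steps follows the meta-substituent rules I state in the "Why" lines.

## Retrosynthetic overview
1. Target ⇐ Claisen rearrangement of a 6‑O‑prenyl benzofuran. This sets the C7 reverse‑prenyl group late, regiospecifically and in one step. The A‑ring phenol is masked as a pivalate.
2. The 6‑O‑prenyl ether ⇐ selective O‑prenylation of a benzofuran‑4,6‑diol. The A‑ring allyl group is converted to prenyl by cross‑metathesis before the Claisen, since metathesis afterwards would attack the new vinyl group.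
3. Key step: the benzofuran ring forms in one operation from symmetrical phloroglucinol and an aryl α‑bromoketone (TiCl4 Friedel–Crafts alkylation, then cyclodehydration). Phloroglucinol's symmetry gives only one regioisomer and avoids Pd coupling.
4. The aryl α‑bromoketone comes from 3′,5′‑dihydroxyacetophenone. Ring order: the chroman is made first, by propargyl Claisen/6π electrocyclization to the chromene and then hydrogenation. The benzofuran is formed next. The allyl group is installed by an ortho‑Claisen.

## Route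

**Step 1**
Reactants: 1 (3′,5′‑dihydroxyacetophenone, 2 equiv); 2 (3‑chloro‑3‑methylbut‑1‑yne, 1 equiv)
Product: 3, 1‑[3‑hydroxy‑5‑(2‑methylbut‑3‑yn‑2‑yloxy)phenyl]ethanone
Conditions: K2CO3, KI, CuI (cat.), DMF, rt
Reagents that add atoms: 3‑chloro‑3‑methylbut‑1‑yne, C#CC(C)(C)Cl
Why: Cu‑assisted O‑propargylation (Williamson type) of a symmetric diol. Excess diol favors the mono‑ether.

**Step 2**
Reactants: 3
Product: 4, 1‑(7‑hydroxy‑2,2‑dimethyl‑2H‑chromen‑5‑yl)ethanone
Conditions: PhNEt2, 210 °C, 2 h
Reagents that add atoms: none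
Why: Aromatic propargyl Claisen, then 1,5‑H shift and 6π‑electrocyclization, builds the pyran ring. The meta acetyl group favors closure at the adjacent carbon, and the meta OH favors the remote one; both point to C6 (ortho to acetyl). The angular isomer is a minor, separable by‑product.

**Step 3**
Reactants: 4
Product: 5, 1‑(7‑hydroxy‑2,2‑dimethylchroman‑5‑yl)ethanone
Conditions: H2 (1 atm), 10% Pd/C, EtOAc, rt, 1 h
Reagents that add atoms: none
Why: The chromene C3=C4 is the only alkene present, so it is reduced selectively. The gem‑dimethyl chroman is then complete, and no stereocenter is formed.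

**Step 4**
Reactants: 5; 6 (allyl bromide)
Product: 7, 1‑(7‑allyloxy‑2,2‑dimethylchroman‑5‑yl)ethanone
Conditions: K2CO3, acetone, reflux
Reagents that add atoms: allyl bromide, C=CCBr
Why: Williamson O‑allylation of the only free phenol.

**Step 5**
Reactants: 7
Product: 8, 1‑(6‑allyl‑7‑hydroxy‑2,2‑dimethylchroman‑5‑yl)ethanone
Conditions: PhNEt2, 200 °C (sealed tube or microwave), 1 h
Reagents that add atoms: none
Why: Aromatic Claisen [3,3]. The C5 acetyl group (adjacent‑position directing) and the C8a ether oxygen (remote‑position directing) both favor allyl delivery to C6 over C8. This places the future A‑ring prenyl carbon ortho to both the OH and the acetyl group.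

**Step 6**
Reactants: 8; 9 (pivaloyl chloride)
Product: 10, 1‑[6‑allyl‑2,2‑dimethyl‑7‑(pivaloyloxy)chroman‑5‑yl]ethanone
Conditions: PivCl, Et3N, DMAP (cat.), CH2Cl2, 0 °C to rt
Reagents that add atoms: pivaloyl chloride, CC(C)(C)C(=O)Cl
Why: The phenol is masked as a pivalate. The pivalate survives TiCl4, K2CO3 and 190 °C, and LiAlH4 removes it in the last step.

**Step 7**
Reactants: 10; 11 (NBS)
Product: 12, 2‑bromo‑1‑[6‑allyl‑2,2‑dimethyl‑7‑(pivaloyloxy)chroman‑5‑yl]ethanone
Conditions: (i) TMSOTf, Et3N, CH2Cl2, 0 °C; (ii) NBS, THF, −78 to 0 °C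
Reagents that add atoms: NBS, O=C1CCC(=O)N1Br. TMSOTf is not retained.
Why: The in‑situ silyl enol ether is far more nucleophilic than the terminal alkene or the arene, so bromination is chemoselective at the methyl group.

**Step 8 (key step)**
Reactants: 12; 13 (phloroglucinol, 3 equiv)
Product: 14, 2‑[6‑allyl‑2,2‑dimethyl‑7‑(pivaloyloxy)chroman‑5‑yl]benzofuran‑4,6‑diol
Conditions: TiCl4 (1.5 equiv), CF3CH2OH/CH2Cl2, 0 °C to 50 °C
Reagents that add atoms: phloroglucinol, Oc1cc(O)cc(O)c1
Why: Proposed new method: Ti‑phloroglucinolate is alkylated at carbon by the α‑bromoketone (Friedel–Crafts SN2). The resulting o‑hydroxyphenyl ketone then cyclizes to a hemiketal and dehydrates to the aromatic benzofuran. This is the closest known reaction, the TiCl4‑promoted phenol plus α‑haloketone benzofuran synthesis. The symmetry of phloroglucinol gives a single 4,6‑diol regioisomer, excess phloroglucinol limits dialkylation, and no stereocenter is involved.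

**Step 9**
Reactants: 14; 15 (prenyl bromide)
Product: 16, 2‑[6‑allyl‑2,2‑dimethyl‑7‑(pivaloyloxy)chroman‑5‑yl]‑6‑(prenyloxy)benzofuran‑4‑ol
Conditions: prenyl bromide (1.0 equiv), K2CO3 (1.0 equiv), acetone, 0 °C to rt
Reagents that add atoms: prenyl bromide, CC(C)=CCBr
Why: Williamson O‑alkylation. The 6‑OH is less hindered than the 4‑OH, which sits peri to C3–H, so 6‑O alkylation predominates and the minor 4‑O isomer is removed chromatographically.

**Step 10**
Reactants: 16; 17 (2‑methylbut‑2‑ene)
Product: 18, 6‑(prenyloxy)‑2‑[6‑prenyl‑2,2‑dimethyl‑7‑(pivaloyloxy)chroman‑5‑yl]benzofuran‑4‑ol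
Conditions: Hoveyda–Grubbs II (5 mol%), 1,4‑benzoquinone (10 mol%), 2‑methylbut‑2‑ene (30 equiv), CH2Cl2, 40 °C
Reagents that add atoms: 2‑methylbut‑2‑ene, CC=C(C)C (transfers =CMe2)
Why: Cross‑metathesis converts the terminal allyl group to prenyl. The O‑prenyl ether undergoes only degenerate exchange with the same reagent, and the quinone suppresses Ru–H isomerization. This step must precede the Claisen, otherwise the new vinyl group would also be metathesized.

**Step 11**
Reactants: 18
Product: 19, 7‑(1,1‑dimethylallyl)‑2‑[6‑prenyl‑2,2‑dimethyl‑7‑(pivaloyloxy)chroman‑5‑yl]benzofuran‑4,6‑diol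
Conditions: PhNEt2, 180–190 °C, sealed tube, 1 h
Reagents that add atoms: none
Why: Aromatic Claisen of the prenyl ether transposes the allyl terminus, so it bonds through the CMe2 carbon and gives the reverse‑prenyl quaternary centre. Rearrangement goes to C7 (the position next to the ring‑fusion carbon, as in 7‑allyloxycoumarins going to C8), not the doubly O‑flanked C5. The amine base prevents acid‑driven cyclization of the product to a coumaran.

**Step 12**
Reactants: 19
Product: 20, Artopetelin C
Conditions: LiAlH4 (4 equiv), THF, 0 °C to rt; then aqueous NH4Cl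
Reagents that add atoms: none
Why: Hydride cleaves the hindered aryl pivalate. The benzofuran, the vinyl group, the prenyl group and the chroman are inert, and the free phenols are regenerated.

## Compound list
1 | 3′,5′‑dihydroxyacetophenone | CC(=O)c1cc(O)cc(O)c1 | starting material
2 | 3‑chloro‑3‑methylbut‑1‑yne | C#CC(C)(C)Cl | starting material
3 | 1‑[3‑hydroxy‑5‑(2‑methylbut‑3‑yn‑2‑yloxy)phenyl]ethanone | CC(=O)c1cc(O)cc(OC(C)(C)C#C)c1 | intermediate
4 | 1‑(7‑hydroxy‑2,2‑dimethyl‑2H‑chromen‑5‑yl)ethanone | CC(=O)c1cc(O)cc2OC(C)(C)C=Cc12 | intermediate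
5 | 1‑(7‑hydroxy‑2,2‑dimethylchroman‑5‑yl)ethanone | CC(=O)c1cc(O)cc2OC(C)(C)CCc12 | intermediate
6 | allyl bromide | C=CCBr | starting material
7 | 1‑(7‑allyloxy‑2,2‑dimethylchroman‑5‑yl)ethanone | CC(=O)c1cc(OCC=C)cc2OC(C)(C)CCc12 | intermediate
8 | 1‑(6‑allyl‑7‑hydroxy‑2,2‑dimethylchroman‑5‑yl)ethanone | CC(=O)c1c(CC=C)c(O)cc2OC(C)(C)CCc12 | intermediate
9 | pivaloyl chloride | CC(C)(C)C(=O)Cl | starting material
10 | 1‑[6‑allyl‑2,2‑dimethyl‑7‑(pivaloyloxy)chroman‑5‑yl]ethanone | CC(=O)c1c(CC=C)c(OC(=O)C(C)(C)C)cc2OC(C)(C)CCc12 | intermediate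
11 | N‑bromosuccinimide | O=C1CCC(=O)N1Br | starting material
12 | 2‑bromo‑1‑[6‑allyl‑2,2‑dimethyl‑7‑(pivaloyloxy)chroman‑5‑yl]ethanone | BrCC(=O)c1c(CC=C)c(OC(=O)C(C)(C)C)cc2OC(C)(C)CCc12 | intermediate
13 | phloroglucinol | Oc1cc(O)cc(O)c1 | starting material
14 | 2‑[6‑allyl‑2,2‑dimethyl‑7‑(pivaloyloxy)chroman‑5‑yl]benzofuran‑4,6‑diol | Oc1cc(O)c2cc(oc2c1)-c3c(CC=C)c(OC(=O)C(C)(C)C)cc4OC(C)(C)CCc34 | intermediate
15 | prenyl bromide | CC(C)=CCBr | starting material
16 | 6‑(prenyloxy)benzofuran‑4‑ol bearing the allyl/pivalate chroman at C2 | CC(C)=CCOc1cc(O)c2cc(oc2c1)-c3c(CC=C)c(OC(=O)C(C)(C)C)cc4OC(C)(C)CCc34 | intermediate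
17 | 2‑methylbut‑2‑ene | CC=C(C)C | starting material
18 | 6‑(prenyloxy)benzofuran‑4‑ol bearing the prenyl/pivalate chroman at C2 | CC(C)=CCOc1cc(O)c2cc(oc2c1)-c3c(CC=C(C)C)c(OC(=O)C(C)(C)C)cc4OC(C)(C)CCc34 | intermediate
19 | 7‑(1,1‑dimethylallyl) benzofuran‑4,6‑diol bearing the pivaloyl‑protected prenyl chroman at C2 | C=CC(C)(C)c1c(O)cc(O)c2cc(oc12)-c3c(CC=C(C)C)c(OC(=O)C(C)(C)C)cc4OC(C)(C)CCc34 | intermediate
20 | Artopetelin C | C=CC(C)(C)c1c(O)cc(O)c2cc(-c3c(CC=C(C)C)c(O)cc4c3CCC(C)(C)O4)oc12 | target

## Totals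
- Total steps: 12.
- Longest linear sequence: 12 (1 → 3 → 4 → 5 → 7 → 8 → 10 → 12 → 14 → 16 → 18 → 19 → 20). Phloroglucinol enters at step 8.

## Three steps most likely to fail
1. **Step 8 (Ti‑mediated phloroglucinol annulation).** The aryl ketone is hindered. TiCl4 may also ionize the 2,2‑dimethylchroman C–O bond or attack the allyl group.
   Fallback: build the benzofuran by Pd‑catalysed α‑arylation of methyl ketone 10 with a 2‑iodo‑3,5‑bis(MOM‑oxy)phenol, followed by mild acid cyclodehydration, and then deprotect.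
2. **Step 9 (6‑O versus 4‑O prenylation of the diol).** The selectivity may be only modest.
   Fallback: fix the reverse‑prenyl regiochemistry early instead. Do the Claisen on the symmetrical 3,5‑bis(MOM‑oxy)phenyl prenyl ether to get the 2‑reverse‑prenyl phenol, then use the fallback 1 benzofuran construction.
3. **Step 11 (Claisen to the reverse‑prenyl group).** It may give the C5 regioisomer, or the product may cyclize or isomerize to a normal prenyl group.
   Fallback: abandon the [3,3] route. Install the quaternary carbon by acid‑catalysed ortho‑propargylation of the 6‑OH benzofuran with 2‑methylbut‑3‑yn‑2‑ol, then Lindlar semihydrogenation of the alkyne.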